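The route rests on cutting C3–C4, the bond between the methylene next to the C2 carbinol and the CH of the (4E)-trisubstituted alkene. C1, C2 and C3 of the chain are the carbon skeleton of (R)-malic acid minus its distal carboxyl. C3 is therefore made as a primary radical by electroreductive loss of CO2 from the N-hydroxyphthalimide ester of acetonide-protected malic acid and is captured on nickel by the (E)-alkenyl group of a C14 iodide. One operation forges C3–C4, keeps the alkene geometry and carries C2 in from the chiral pool. The dioxolanone carbonyl (C1) later becomes the ketone on the resorcinol ring through a Weinreb amide.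

Key step: step 4

Assumption: C2 is (R) as drawn, which maps onto (R)-malic acid; its acetonide acid 7 is taken as a catalogue compound (otherwise it is the product of (R)-malic acid with 2,2-dimethoxypropane and acid).

Step 1
Reactants: 1 propyne; 2 geranyl bromide, (2E)-1-bromo-3,7-dimethylocta-2,6-diene
Product: 4 (5E)-6,10-dimethylundeca-5,9-dien-1-yne, via 1,3-dilithiopropyne 3 (not isolated)
Conditions: n-BuLi (2.1 equiv), TMEDA, Et2O/hexane, –78 → 0 °C; then 2, –78 °C → rt; aq NH4Cl
Reagents that add atoms: none
Why: Propargylation with the propyne dianion: double deprotonation gives 1,3-dilithiopropyne, whose sp3 terminus is the more nucleophilic and displaces the primary allylic bromide by SN2 without touching the (E)-alkene, the acetylide end being protonated on work-up.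

Step 2
Reactants: 4 (5E)-6,10-dimethylundeca-5,9-dien-1-yne
Product: 6 (1E,5E)-1-iodo-2,6,10-trimethylundeca-1,5,9-triene, via alkenylalane 5 (not isolated)
Conditions: AlMe3 (3 equiv), Cp2ZrCl2 (0.25 equiv), CH2Cl2, 0 °C → rt; then I2, THF, –30 → 0 °C
Reagents that add atoms: trimethylaluminium, C[Al](C)C; iodine, I-I
Why: Negishi zirconium-catalysed carboalumination adds methyl and aluminium syn across the terminal alkyne with methyl at the internal carbon, and iodinolysis of the C–Al bond with retention should fix the (E)-trisubstituted iodoalkene while the isolated trisubstituted alkenes stay inert.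

Step 3
Reactants: 7 2-[(4R)-2,2-dimethyl-5-oxo-1,3-dioxolan-4-yl]acetic acid
Product: 8 1,3-dioxoisoindolin-2-yl 2-[(4R)-2,2-dimethyl-5-oxo-1,3-dioxolan-4-yl]acetate
Conditions: N-hydroxyphthalimide, N,N'-diisopropylcarbodiimide, DMAP (cat.), CH2Cl2, rt
Reagents that add atoms: N-hydroxyphthalimide, O=C1c2ccccc2C(=O)N1O
Why: Carbodiimide (Steglich-type) esterification of the free carboxylic acid with N-hydroxyphthalimide should give the redox-active ester under neutral conditions that leave the dioxolanone and its stereocentre untouched.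

Step 4
Reactants: 8 1,3-dioxoisoindolin-2-yl 2-[(4R)-2,2-dimethyl-5-oxo-1,3-dioxolan-4-yl]acetate (1.5 equiv); 6 (1E,5E)-1-iodo-2,6,10-trimethylundeca-1,5,9-triene
Product: 9 (5R)-2,2-dimethyl-5-[(2E,6E)-3,7,11-trimethyldodeca-2,6,10-trien-1-yl]-1,3-dioxolan-4-one
Conditions: NiCl2·6H2O (10 mol %), 2,2'-bipyridine (10 mol %), AgNO3 (0.3 equiv), DMF, Mg anode / RVC cathode, undivided cell, constant current, rt
Reagents that add atoms: none
Why: Nickel-electrocatalytic decarboxylative alkenylation of a redox-active ester: cathodically generated low-valent nickel–bipyridine adds oxidatively to the C–I bond of 6 to give an alkenyl divalent nickel species, while single-electron reduction of 8 (by low-valent nickel or at the silver-nanoparticle-coated cathode formed from AgNO3) expels phthalimide anion and CO2 and leaves the primary radical at the future C3. Capture of this radical gives a trivalent nickel species whose reductive elimination forms the C3–C4 bond, the Mg anode supplying the electrons. The closest known reaction type is the silver-assisted nickel-electrocatalytic coupling of N-hydroxyphthalimide esters with alkenyl iodides used to assemble the trisubstituted alkenes of polyene terpenes. The step closes no ring and creates no stereocentre; the C2 stereocentre sits next to the radical carbon, is not part of it and should not epimerise under these neutral conditions. It needs retention of the (E)-geometry at C4=C5, secured by stereoretentive oxidative addition and reductive elimination at the sp2 carbon, and cross-coupling over reduction or dimerisation of the radical, secured by its slow release at the modified cathode and the excess of 8.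

Step 5
Reactants: 9 (5R)-2,2-dimethyl-5-[(2E,6E)-3,7,11-trimethyldodeca-2,6,10-trien-1-yl]-1,3-dioxolan-4-one
Product: 10 (2R,4E,8E)-2-hydroxy-N-methoxy-N,5,9,13-tetramethyltetradeca-4,8,12-trienamide
Conditions: MeNHOMe·HCl (2 equiv), i-PrMgCl (4 equiv), THF, –20 → 0 °C; aq NH4Cl
Reagents that add atoms: N,O-dimethylhydroxylamine hydrochloride, CNOC.Cl
Why: Weinreb aminolysis of the activated lactone carbonyl by the magnesium amide opens the dioxolanone, the hemiketal alkoxide loses acetone to free the C2 hydroxyl, and the low temperature and weakly basic amide should keep the α-stereocentre intact.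

Step 6
Reactants: 11 4-bromoresorcinol (4-bromobenzene-1,3-diol)
Product: 12 1-bromo-2,4-bis(methoxymethoxy)benzene
Conditions: MOMCl (2.5 equiv), i-Pr2NEt, CH2Cl2, 0 °C → rt
Reagents that add atoms: chloromethyl methyl ether (MOMCl), COCCl
Why: O-Alkylation of both phenols (Williamson-type) under amine base should give the bis-MOM ether, which is stable to organolithiums and coordinates the ortho lithium.

Step 7
Reactants: 10 (2R,4E,8E)-2-hydroxy-N-methoxy-N,5,9,13-tetramethyltetradeca-4,8,12-trienamide; 12 1-bromo-2,4-bis(methoxymethoxy)benzene (2.5 equiv)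
Product: 14 (2R,4E,8E)-1-[2,4-bis(methoxymethoxy)phenyl]-2-hydroxy-5,9,13-trimethyltetradeca-4,8,12-trien-1-one, via aryllithium 13 (not isolated)
Conditions: 12, n-BuLi (2.4 equiv), THF, –78 °C; then 10, –78 → –20 °C; aq NH4Cl
Reagents that add atoms: none
Why: Bromine–lithium exchange gives the aryllithium, one equivalent of which removes the hydroxyl proton while a second adds to the amide to give a chelated tetrahedral adduct that releases the ketone only on quench (Weinreb ketone synthesis), so over-addition should not occur and C2 is not touched.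

Step 8
Reactants: 14 (2R,4E,8E)-1-[2,4-bis(methoxymethoxy)phenyl]-2-hydroxy-5,9,13-trimethyltetradeca-4,8,12-trien-1-one
Product: 15 (2R,4E,8E)-1-(2,4-dihydroxyphenyl)-2-hydroxy-5,9,13-trimethyltetradeca-4,8,12-trien-1-one
Conditions: 3 M HCl (aq), MeOH, rt
Reagents that add atoms: none
Why: Acid-catalysed acetal cleavage (MOM removal) in methanol should free both phenols, the ortho one assisted by the carbonyl, under conditions dilute and cool enough to spare the trisubstituted alkenes and the α-ketol stereocentre.

Compound list
1 | propyne (prop-1-yne) | CC#C | starting material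
2 | geranyl bromide, (2E)-1-bromo-3,7-dimethylocta-2,6-diene | CC(C)=CCC/C(C)=C/CBr | starting material
3 | 1,3-dilithiopropyne | [Li]CC#C[Li] | intermediate
4 | (5E)-6,10-dimethylundeca-5,9-dien-1-yne | CC(C)=CCC/C(C)=C/CCC#C | intermediate
5 | dimethyl[(1E,5E)-2,6,10-trimethylundeca-1,5,9-trien-1-yl]alane | CC(C)=CCC/C(C)=C/CC/C(C)=C/[Al](C)C | intermediate
6 | (1E,5E)-1-iodo-2,6,10-trimethylundeca-1,5,9-triene | CC(C)=CCC/C(C)=C/CC/C(C)=C/I | intermediate
7 | 2-[(4R)-2,2-dimethyl-5-oxo-1,3-dioxolan-4-yl]acetic acid | CC1(C)O[C@H](CC(=O)O)C(=O)O1 | starting material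
8 | 1,3-dioxoisoindolin-2-yl 2-[(4R)-2,2-dimethyl-5-oxo-1,3-dioxolan-4-yl]acetate | CC1(C)O[C@H](CC(=O)ON2C(=O)c3ccccc3C2=O)C(=O)O1 | intermediate
9 | (5R)-2,2-dimethyl-5-[(2E,6E)-3,7,11-trimethyldodeca-2,6,10-trien-1-yl]-1,3-dioxolan-4-one | CC(C)=CCC/C(C)=C/CC/C(C)=C/C[C@H]1OC(C)(C)OC1=O | intermediate
10 | (2R,4E,8E)-2-hydroxy-N-methoxy-N,5,9,13-tetramethyltetradeca-4,8,12-trienamide | CC(C)=CCC/C(C)=C/CC/C(C)=C/C[C@@H](O)C(=O)N(C)OC | intermediate
11 | 4-bromoresorcinol (4-bromobenzene-1,3-diol) | Oc1ccc(Br)c(O)c1 | starting material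
12 | 1-bromo-2,4-bis(methoxymethoxy)benzene | COCOc1ccc(Br)c(OCOC)c1 | intermediate
13 | [2,4-bis(methoxymethoxy)phenyl]lithium | [Li]c1ccc(OCOC)cc1OCOC | intermediate
14 | (2R,4E,8E)-1-[2,4-bis(methoxymethoxy)phenyl]-2-hydroxy-5,9,13-trimethyltetradeca-4,8,12-trien-1-one | CC(C)=CCC/C(C)=C/CC/C(C)=C/C[C@@H](O)C(=O)c1ccc(OCOC)cc1OCOC | intermediate
15 | (2R,4E,8E)-1-(2,4-dihydroxyphenyl)-2-hydroxy-5,9,13-trimethyltetradeca-4,8,12-trien-1-one | CC(C)=CCC/C(C)=C/CC/C(C)=C/C[C@@H](O)C(=O)c1ccc(O)cc1O | target

Total step count: 8
Longest linear sequence: 6 steps (steps 1, 2, 4, 5, 7, 8)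

Steps most likely to fail

Step 4. Reduction of the redox-active ester may outrun radical capture, giving hydrodecarboxylation or radical dimerisation. Ring-opening β-oxygen elimination at the alkylnickel stage or partial loss of alkene geometry could also lower the yield. The fallback sets out from 6 and comes back to the route at 10, forming the same C3–C4 bond by epoxide opening. Iodine–lithium exchange on 6 (t-BuLi, Et2O, –78 °C) would give (1E,5E)-2,6,10-trimethylundeca-1,5,9-trien-1-yllithium F1. Transmetalation with MgBr2·OEt2 would give (1E,5E)-2,6,10-trimethylundeca-1,5,9-trien-1-ylmagnesium bromide F2. With CuI (10 mol %) in THF at –40 °C, F2 should open commercial methyl (R)-glycidate (COC(=O)[C@H]1CO1) at its CH2 terminus in a copper-catalysed SN2 reaction. This would give methyl (2R,4E,8E)-2-hydroxy-5,9,13-trimethyltetradeca-4,8,12-trienoate F3, with C2 delivered unchanged from the epoxide. Treatment of F3 with MeNHOMe·HCl and i-PrMgCl as in step 5 should give 10.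

Step 8. Acid may promote cycloetherification of the C2 hydroxyl onto the protonated C4=C5 alkene, hydration or migration of the alkenes, and enolisation that erodes C2. The fallback sets out from 11 and comes back to the route at 15, using a protecting group removed under neutral conditions. 11 would be allylated twice (allyl bromide, K2CO3, acetone, reflux) to 1-bromo-2,4-bis(allyloxy)benzene F4. Mg turnings and LiCl in THF would convert F4 into [2,4-bis(allyloxy)phenyl]magnesium bromide F5. Added to 10 (2.5 equiv, THF, 0 °C), F5 should give (2R,4E,8E)-1-[2,4-bis(allyloxy)phenyl]-2-hydroxy-5,9,13-trimethyltetradeca-4,8,12-trien-1-one F6. Pd(PPh3)4 (5 mol %) and morpholine in THF at rt would then remove both allyl groups through π-allyl complexes (Tsuji–Trost deallylation) and give 15.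

Step 7. Addition to the alkoxide-bearing amide may be sluggish, with incomplete conversion or enolisation on warming. The fallback sets out from 10 and comes back to the route at 15. 10 would be silylated (TESCl, imidazole, CH2Cl2) to (2R,4E,8E)-N-methoxy-N,5,9,13-tetramethyl-2-[(triethylsilyl)oxy]tetradeca-4,8,12-trienamide F7. As an ordinary α-silyloxy Weinreb amide, F7 should take up 13 (1.3 equiv, THF, –78 °C) to give (2R,4E,8E)-1-[2,4-bis(methoxymethoxy)phenyl]-5,9,13-trimethyl-2-[(triethylsilyl)oxy]tetradeca-4,8,12-trien-1-one F8. The acid of step 8 would then remove the silyl group together with both MOM groups and give 15.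

Further compounds
F1 | step 4 | (1E,5E)-2,6,10-trimethylundeca-1,5,9-trien-1-yllithium | CC(C)=CCC/C(C)=C/CC/C(C)=C/[Li]
F2 | step 4 | (1E,5E)-2,6,10-trimethylundeca-1,5,9-trien-1-ylmagnesium bromide | CC(C)=CCC/C(C)=C/CC/C(C)=C/[Mg]Br
F3 | step 4 | methyl (2R,4E,8E)-2-hydroxy-5,9,13-trimethyltetradeca-4,8,12-trienoate | CC(C)=CCC/C(C)=C/CC/C(C)=C/C[C@@H](O)C(=O)OC
F4 | step 8 | 1-bromo-2,4-bis(allyloxy)benzene | C=CCOc1ccc(Br)c(OCC=C)c1
F5 | step 8 | [2,4-bis(allyloxy)phenyl]magnesium bromide | C=CCOc1ccc([Mg]Br)c(OCC=C)c1
F6 | step 8 | (2R,4E,8E)-1-[2,4-bis(allyloxy)phenyl]-2-hydroxy-5,9,13-trimethyltetradeca-4,8,12-trien-1-one | CC(C)=CCC/C(C)=C/CC/C(C)=C/C[C@@H](O)C(=O)c1ccc(OCC=C)cc1OCC=C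
F7 | step 7 | (2R,4E,8E)-N-methoxy-N,5,9,13-tetramethyl-2-[(triethylsilyl)oxy]tetradeca-4,8,12-trienamide | CC(C)=CCC/C(C)=C/CC/C(C)=C/C[C@@H](O[Si](CC)(CC)CC)C(=O)N(C)OC
F8 | step 7 | (2R,4E,8E)-1-[2,4-bis(methoxymethoxy)phenyl]-5,9,13-trimethyl-2-[(triethylsilyl)oxy]tetradeca-4,8,12-trien-1-one | CC(C)=CCC/C(C)=C/CC/C(C)=C/C[C@@H](O[Si](CC)(CC)CC)C(=O)c1ccc(OCOC)cc1OCOC
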